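**Retrosynthetic overview**
- The target is a (2S,4R)-7,3',4'-trihydroxyflavan (rings A, C, B) joined from its C4 to C8 of (2R,3R)-epigallocatechin (rings D, F, E); it is released last by hydrogenolysis of its nona-benzyl ether.
- Ring E is attached to lower C2 by adding an arylzinc to the ring F oxocarbenium ion (from the lactol acetate), cis to the C3 benzyloxy group.
- The strategy rests on ring F: its O1–C2 and C3–C4 bonds end on ring D's C8a oxygen and C4a, the two termini of an ortho-quinone methide with lower C4 as the exocyclic methylene, and C3 carries the oxygen of an α-oxyaldehyde. Ring F is therefore closed by an aminocatalytic formal [4+2] between the ring D quinone methide (from a sulfone) and the enamine of benzyloxyacetaldehyde.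
- The sulfone comes from a ring D salicylaldehyde. The upper C4–ring D bond is made by Friedel–Crafts alkylation of the symmetric 4-benzyloxy-2,6-dihydroxybenzaldehyde with a flavan-4-ol, which fixes the 2,4-trans relation.
- Rings A and C come from 7-benzyloxychromone, and ring B is added by asymmetric conjugate arylation (upper C2). Order of assembly: A/C, then B, then D, then F closed, then E.

Key step: step 9

Assumption: in step 2 the (R)-configured pyridine-oxazoline ligand is taken to give the 2S flavanone, by analogy with the facial sense this catalyst shows with cyclic enones; if the sense proved opposite, the (S)-ligand would be used.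

**Step 1**
Reactants: 1 7-hydroxy-4H-chromen-4-one
Product: 2 7-(benzyloxy)-4H-chromen-4-one
Conditions: BnBr, K2CO3, DMF, rt
Reagents that add atoms: benzyl bromide, BrCc1ccccc1
Why: Williamson etherification of the acidic 7-hydroxyl (a vinylogous acid) should proceed cleanly and creates no stereocentre.

**Step 2**
Reactants: 2 7-(benzyloxy)-4H-chromen-4-one; 3 [3,4-bis(benzyloxy)phenyl]boronic acid
Product: 4 (2S)-7-(benzyloxy)-2-[3,4-bis(benzyloxy)phenyl]chroman-4-one
Conditions: Pd(OCOCF3)2 (5 mol%), (R)-4-tert-butyl-2-(pyridin-2-yl)-4,5-dihydrooxazole (6 mol%), NH4PF6 (30 mol%), H2O (5 equiv), ClCH2CH2Cl, 60 °C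
Reagents that add atoms: none
Why: Palladium-catalysed asymmetric conjugate addition of an arylboronic acid to a chromone (aryl transfer from boron to divalent palladium, insertion of the enone, protonolysis) is an established flavanone synthesis, and the tert-butyl group of the ligand selects the enone face so that upper C2 is set as S.

**Step 3**
Reactants: 4 (2S)-7-(benzyloxy)-2-[3,4-bis(benzyloxy)phenyl]chroman-4-one
Product: 5 (2S,4S)-7-(benzyloxy)-2-[3,4-bis(benzyloxy)phenyl]chroman-4-ol (2,4-cis)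
Conditions: NaBH4, THF/MeOH, 0 °C
Reagents that add atoms: none
Why: Borohydride 1,2-reduction of a flavanone should give the 2,4-cis alcohol by axial hydride delivery; the C4 configuration is of no consequence because it is lost on ionisation in step 5.

**Step 4**
Reactants: 6 2,4,6-trihydroxybenzaldehyde
Product: 7 4-(benzyloxy)-2,6-dihydroxybenzaldehyde
Conditions: BnBr (1.0 equiv), KHCO3, DMF, rt to 40 °C
Reagents that add atoms: benzyl bromide, BrCc1ccccc1
Why: Williamson mono-etherification should fall on the 4-hydroxyl, which is para to the formyl group, most acidic and the only one not tied up in a hydrogen bond to the carbonyl.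

**Step 5**
Reactants: 5 (2S,4S)-flavan-4-ol; 7 4-(benzyloxy)-2,6-dihydroxybenzaldehyde (3 equiv)
Product: 8 4-(benzyloxy)-3-{(2S,4R)-7-(benzyloxy)-2-[3,4-bis(benzyloxy)phenyl]chroman-4-yl}-2,6-dihydroxybenzaldehyde (2,4-trans)
Conditions: BF3·OEt2 (1 equiv), CH2Cl2/1,4-dioxane, −20 to 0 °C
Reagents that add atoms: none
Why: Friedel–Crafts alkylation with loss of water, through the 7-alkoxy-stabilised flavan-4-yl cation (the biomimetic interflavan coupling), meets an arene whose two nucleophilic CH positions are equivalent, so one regioisomer is possible, and pseudoaxial attack on the half-chair cation anti to the equatorial C2 aryl group should set upper C4 as R (2,4-trans), the minor cis isomer being removed by chromatography.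

**Step 6**
Reactants: 8 dihydroxy aldehyde from step 5
Product: 9 4,6-bis(benzyloxy)-3-{(2S,4R)-7-(benzyloxy)-2-[3,4-bis(benzyloxy)phenyl]chroman-4-yl}-2-hydroxybenzaldehyde
Conditions: BnBr (1.05 equiv), K2CO3, DMF, rt
Reagents that add atoms: benzyl bromide, BrCc1ccccc1
Why: Williamson etherification should select the less hindered of the two chelated hydroxyls (the one next to the ring hydrogen), leaving free the hydroxyl shielded by the flavanyl group and hydrogen-bonded to the aldehyde, which is the one that becomes O1 of ring F.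

**Step 7**
Reactants: 9 salicylaldehyde from step 6
Product: 10 3,5-bis(benzyloxy)-6-{(2S,4R)-7-(benzyloxy)-2-[3,4-bis(benzyloxy)phenyl]chroman-4-yl}-2-(hydroxymethyl)phenol
Conditions: NaBH4, THF/EtOH, 0 °C; aq. NH4Cl quench at 0 °C, crude product used at once
Reagents that add atoms: none
Why: Borohydride reduction of the aldehyde at low temperature should stop at the salicyl alcohol, which is kept cold and neutral because this electron-rich ring ionises easily.

**Step 8**
Reactants: 10 salicyl alcohol from step 7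
Product: 11 3,5-bis(benzyloxy)-6-{(2S,4R)-7-(benzyloxy)-2-[3,4-bis(benzyloxy)phenyl]chroman-4-yl}-2-[(4-methylphenyl)sulfonylmethyl]phenol
Conditions: p-TolSO2H (1.5 equiv, freshly liberated from its sodium salt), CH2Cl2, rt
Reagents that add atoms: p-toluenesulfinic acid, Cc1ccc(cc1)S(=O)O
Why: Acid-promoted ionisation of the ortho-hydroxybenzyl alcohol and S-alkylation of the sulfinic acid, with loss of water, is the standard preparation of 2-(sulfonylmethyl)phenols, and the mild acid should leave the interflavan bond of this 5-deoxy upper unit intact.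

**Step 9**
Reactants: 11 ring D sulfone; 12 (benzyloxy)acetaldehyde (3 equiv, added slowly)
Product: 14 ring F lactol (3R)-3,5,7-tris(benzyloxy)-8-{(2S,4R)-7-(benzyloxy)-2-[3,4-bis(benzyloxy)phenyl]chroman-4-yl}chroman-2-ol (both C2 anomers), via ring D ortho-quinone methide 13 (not isolated)
Conditions: (S)-α,α-diphenylprolinol trimethylsilyl ether (20 mol%), Na2CO3 (1.5 equiv), CHCl3, 0 °C to rt
Reagents that add atoms: none
Why: Na2CO3 deprotonates the ring D phenol of 11 and p-toluenesulfinate leaves by 1,4-elimination to give ortho-quinone methide 13, while 12 condenses with the prolinol catalyst to the E-enamine. The enamine α-carbon adds to the exocyclic methylene of 13 (Michael step, lower C3–C4 bond) and the rearomatised phenoxide then closes onto the iminium carbon (O1–C2 bond), so ring F forms by 6-exo-trig N,O-acetalisation, and hydrolysis releases lactol 14 and the catalyst. This is the aminocatalytic asymmetric formal [4+2] annulation of in situ ortho-quinone methides with aldehydes to chroman-2-ols, here with an α-oxyaldehyde as the enamine partner. The only new fixed stereocentre, lower C3, is set by the catalyst: the diphenyl(trimethylsilyloxy)methyl group blocks one face of the s-trans E-enamine, so the methide is taken up on the open face and the (S)-catalyst should give 3R, the sense known for Michael additions of aldehydes under this catalyst. The step needs one regiochemistry and one enamine face; the first is secured because 11 has a single free phenol, flanked by the flavanyl group and the sulfonylmethyl carbon, so only the methide that leads to the 4-to-8 linkage can form, and the second because the upper stereocentres lie five bonds from the reacting methylene and should not override the catalyst.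

**Step 10**
Reactants: 14 ring F lactol
Product: 15 (3R)-3,5,7-tris(benzyloxy)-8-{(2S,4R)-7-(benzyloxy)-2-[3,4-bis(benzyloxy)phenyl]chroman-4-yl}chroman-2-yl acetate (anomer mixture)
Conditions: Ac2O, pyridine, DMAP (cat.), CH2Cl2, 0 °C
Reagents that add atoms: acetic anhydride, CC(=O)OC(C)=O
Why: Acylation of the lactol hydroxyl gives the anomeric acetates, both of which converge on the same oxocarbenium ion in step 13, and the short, cold reaction limits epimerisation at C3 through the open hydroxy aldehyde.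

**Step 11**
Reactants: 16 5-bromo-1,2,3-trimethoxybenzene
Product: 17 5-bromobenzene-1,2,3-triol
Conditions: BBr3 (4 equiv), CH2Cl2, −78 °C to rt; then H2O
Reagents that add atoms: none
Why: Boron tribromide cleavage of aryl methyl ethers is reliable and leaves the aryl bromide untouched.

**Step 12**
Reactants: 17 5-bromobenzene-1,2,3-triol
Product: 18 5-bromo-1,2,3-tris(benzyloxy)benzene
Conditions: BnBr (3.5 equiv), K2CO3, DMF, 60 °C, under N2
Reagents that add atoms: benzyl bromide, BrCc1ccccc1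
Why: Threefold Williamson etherification puts on ring E the same protecting group as the rest of the molecule, so one hydrogenolysis finishes the synthesis.

**Step 13**
Reactants: 15 lactol acetate; 18 5-bromo-1,2,3-tris(benzyloxy)benzene (3 equiv)
Product: 21 (2R,3R)-3,5,7-tris(benzyloxy)-8-{(2S,4R)-7-(benzyloxy)-2-[3,4-bis(benzyloxy)phenyl]chroman-4-yl}-2-[3,4,5-tris(benzyloxy)phenyl]chroman (2,3-cis), via aryllithium 19 (not isolated), via arylzinc bromide 20 (not isolated)
Conditions: 18, n-BuLi, toluene/Et2O, −78 °C; ZnBr2 (Et2O); then 15, BF3·OEt2 (2 equiv), CH2Cl2, −78 to −20 °C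
Reagents that add atoms: zinc dibromide, [Zn+2].[Br-].[Br-] (zinc and bromine stay only in intermediate 20); n-butyllithium, [Li]CCCC (lithium stays only in intermediate 19)
Why: Bromine–lithium exchange and transmetalation give arylzinc 20, which adds in a Lewis-acid-promoted C-arylation of the lactol acetate through the ring F oxocarbenium ion; on the half-chair with the C3 benzyloxy group pseudoequatorial the aryl group enters pseudoaxially and therefore cis to C3–OBn, which should set lower C2 as R.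

**Step 14**
Reactants: 21 nona-benzyl ether
Product: 22 (2R,3R)-8-[(2S,4R)-2-(3,4-dihydroxyphenyl)-7-hydroxychroman-4-yl]-2-(3,4,5-trihydroxyphenyl)chroman-3,5,7-triol (target)
Conditions: H2 (1 atm), Pd(OH)2/C, THF/MeOH, rt
Reagents that add atoms: none
Why: Hydrogenolysis of the nine benzyl ethers under neutral conditions is the standard end game for benzylated proanthocyanidins and should leave the cyclic benzylic C2–O bonds and all four stereocentres untouched.

**Compound list**
1 | 7-hydroxy-4H-chromen-4-one | O=c1ccoc2cc(O)ccc12 | starting material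
2 | 7-(benzyloxy)-4H-chromen-4-one | O=c1ccoc2cc(OCc3ccccc3)ccc12 | intermediate
3 | [3,4-bis(benzyloxy)phenyl]boronic acid | OB(O)c1ccc(OCc2ccccc2)c(OCc2ccccc2)c1 | starting material
4 | (2S)-7-(benzyloxy)-2-[3,4-bis(benzyloxy)phenyl]chroman-4-one | c1ccccc1COc1ccc2c(c1)O[C@H](c1ccc(OCc3ccccc3)c(OCc3ccccc3)c1)CC2=O | intermediate
5 | (2S,4S)-7-(benzyloxy)-2-[3,4-bis(benzyloxy)phenyl]chroman-4-ol | c1ccccc1COc1ccc2c(c1)O[C@H](c1ccc(OCc3ccccc3)c(OCc3ccccc3)c1)C[C@@H]2O | intermediate
6 | 2,4,6-trihydroxybenzaldehyde | O=Cc1c(O)cc(O)cc1O | starting material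
7 | 4-(benzyloxy)-2,6-dihydroxybenzaldehyde | O=Cc1c(O)cc(OCc2ccccc2)cc1O | intermediate
8 | 4-(benzyloxy)-3-{(2S,4R)-7-(benzyloxy)-2-[3,4-bis(benzyloxy)phenyl]chroman-4-yl}-2,6-dihydroxybenzaldehyde | c1ccccc1COc1ccc2c(c1)O[C@H](c1ccc(OCc3ccccc3)c(OCc3ccccc3)c1)C[C@H]2c1c(OCc2ccccc2)cc(O)c(C=O)c1O | intermediate
9 | 4,6-bis(benzyloxy)-3-{(2S,4R)-7-(benzyloxy)-2-[3,4-bis(benzyloxy)phenyl]chroman-4-yl}-2-hydroxybenzaldehyde | c1ccccc1COc1ccc2c(c1)O[C@H](c1ccc(OCc3ccccc3)c(OCc3ccccc3)c1)C[C@H]2c1c(OCc2ccccc2)cc(OCc2ccccc2)c(C=O)c1O | intermediate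
10 | 3,5-bis(benzyloxy)-6-{(2S,4R)-7-(benzyloxy)-2-[3,4-bis(benzyloxy)phenyl]chroman-4-yl}-2-(hydroxymethyl)phenol | c1ccccc1COc1ccc2c(c1)O[C@H](c1ccc(OCc3ccccc3)c(OCc3ccccc3)c1)C[C@H]2c1c(OCc2ccccc2)cc(OCc2ccccc2)c(CO)c1O | intermediate
11 | 3,5-bis(benzyloxy)-6-{(2S,4R)-7-(benzyloxy)-2-[3,4-bis(benzyloxy)phenyl]chroman-4-yl}-2-[(4-methylphenyl)sulfonylmethyl]phenol | c1ccccc1COc1ccc2c(c1)O[C@H](c1ccc(OCc3ccccc3)c(OCc3ccccc3)c1)C[C@H]2c1c(OCc2ccccc2)cc(OCc2ccccc2)c(CS(=O)(=O)c2ccc(C)cc2)c1O | intermediate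
12 | (benzyloxy)acetaldehyde | O=CCOCc1ccccc1 | starting material
13 | 3,5-bis(benzyloxy)-2-{(2S,4R)-7-(benzyloxy)-2-[3,4-bis(benzyloxy)phenyl]chroman-4-yl}-6-methylidenecyclohexa-2,4-dien-1-one (ring D ortho-quinone methide) | c1ccccc1COc1ccc2c(c1)O[C@H](c1ccc(OCc3ccccc3)c(OCc3ccccc3)c1)C[C@H]2C1=C(OCc2ccccc2)C=C(OCc2ccccc2)C(=C)C1=O | intermediate
14 | (3R)-3,5,7-tris(benzyloxy)-8-{(2S,4R)-7-(benzyloxy)-2-[3,4-bis(benzyloxy)phenyl]chroman-4-yl}chroman-2-ol (ring F lactol, C2 anomers) | c1ccccc1COc1ccc2c(c1)O[C@H](c1ccc(OCc3ccccc3)c(OCc3ccccc3)c1)C[C@H]2c1c(OCc2ccccc2)cc(OCc2ccccc2)c2c1OC(O)[C@H](OCc1ccccc1)C2 | intermediate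
15 | (3R)-3,5,7-tris(benzyloxy)-8-{(2S,4R)-7-(benzyloxy)-2-[3,4-bis(benzyloxy)phenyl]chroman-4-yl}chroman-2-yl acetate | c1ccccc1COc1ccc2c(c1)O[C@H](c1ccc(OCc3ccccc3)c(OCc3ccccc3)c1)C[C@H]2c1c(OCc2ccccc2)cc(OCc2ccccc2)c2c1OC(OC(C)=O)[C@H](OCc1ccccc1)C2 | intermediate
16 | 5-bromo-1,2,3-trimethoxybenzene | COc1cc(Br)cc(OC)c1OC | starting material
17 | 5-bromobenzene-1,2,3-triol | Oc1cc(Br)cc(O)c1O | intermediate
18 | 5-bromo-1,2,3-tris(benzyloxy)benzene | Brc1cc(OCc2ccccc2)c(OCc2ccccc2)c(OCc2ccccc2)c1 | intermediate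
19 | [3,4,5-tris(benzyloxy)phenyl]lithium | [Li]c1cc(OCc2ccccc2)c(OCc2ccccc2)c(OCc2ccccc2)c1 | intermediate
20 | [3,4,5-tris(benzyloxy)phenyl]zinc bromide | Br[Zn]c1cc(OCc2ccccc2)c(OCc2ccccc2)c(OCc2ccccc2)c1 | intermediate
21 | (2R,3R)-3,5,7-tris(benzyloxy)-8-{(2S,4R)-7-(benzyloxy)-2-[3,4-bis(benzyloxy)phenyl]chroman-4-yl}-2-[3,4,5-tris(benzyloxy)phenyl]chroman | c1ccccc1COc1ccc2c(c1)O[C@H](c1ccc(OCc3ccccc3)c(OCc3ccccc3)c1)C[C@H]2c1c(OCc2ccccc2)cc(OCc2ccccc2)c2c1O[C@H](c1cc(OCc3ccccc3)c(OCc3ccccc3)c(OCc3ccccc3)c1)[C@H](OCc1ccccc1)C2 | intermediate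
22 | (2R,3R)-8-[(2S,4R)-2-(3,4-dihydroxyphenyl)-7-hydroxychroman-4-yl]-2-(3,4,5-trihydroxyphenyl)chroman-3,5,7-triol | Oc1ccc2c(c1)O[C@H](c1ccc(O)c(O)c1)C[C@H]2c1c(O)cc(O)c2c1O[C@H](c1cc(O)c(O)c(O)c1)[C@H](O)C2 | target

**Step count**
Total: 14 steps. Longest linear sequence: 11 steps (steps 1, 2, 3, 5, 6, 7, 8, 9, 10, 13, 14).

**Steps most likely to fail**

Step 9. The enamine may take up the methide with poor face selectivity, the secondary amine may be sequestered by reversible addition to the methide, or self-aldol of the oxyaldehyde may outrun the annulation. The fallback sets lower C3 with a stoichiometric auxiliary and starts from sulfone 11. The phenol of 11 is deprotonated with NaN(SiMe3)2 (THF, −78 °C) and added to the sodium enolate of (S)-4-benzyl-3-[(benzyloxy)acetyl]oxazolidin-2-one. On warming to −20 °C the methide is released and alkylates the chelated enolate on the face away from the benzyl group (Evans-type glycolate alkylation), giving (4S)-4-benzyl-3-[(2R)-2-(benzyloxy)-3-(ring D aryl)propanoyl]oxazolidin-2-one F1. Treating F1 with DBU in THF lets the neighbouring phenol take over the acyl group and gives the (3R)-3-benzyloxy ring F lactone F2. Reduction of F2 with i-Bu2AlH (CH2Cl2, −78 °C) gives lactol 14, where the route is rejoined.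

Step 13. The aryl transfer may favour the thermodynamically preferred 2,3-trans arrangement, or the oxocarbenium ion may lose a proton to the enol ether before it is captured. The fallback uses a trans addition and corrects C3 afterwards; it starts from sulfone 11 and returns at target 22. The annulation of step 9 is run with the (R)-catalyst and (tert-butyldimethylsilyloxy)acetaldehyde to give the (3S)-3-silyloxy lactol F3, which is acetylated to acetate F4. Arylzinc 20 with BF3·OEt2 should then add anti to the bulky silyloxy group, giving the (2R,3S)-2,3-trans silyl ether F5. Bu4NF in THF frees the (2R,3S)-alcohol F6, and Dess–Martin oxidation gives the (2R)-3-ketone F7. LiBH(s-Bu)3 (THF, −78 °C) delivers hydride anti to the C2 aryl group and gives the (2R,3R)-2,3-cis alcohol F8, whose hydrogenolysis (H2, Pd(OH)2/C) gives 22.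

Step 5. The carbonyl-deactivated, chelated ring of 7 may capture the flavan-4-yl cation too slowly, so that elimination to the flav-3-ene and self-alkylation compete, and the 2,4-trans preference may be incomplete. The fallback uses a more nucleophilic arene without a carbonyl group and brings in the formyl carbon afterwards; it starts from flavan-4-ol 5. Coupling of 5 with 3,5-bis(benzyloxy)phenol (BF3·OEt2, CH2Cl2, −40 °C) should give, after separation from the isomer alkylated between the two benzyloxy groups, 3,5-bis(benzyloxy)-2-{(2S,4R)-flavan-4-yl}phenol F9. Magnesium-mediated ortho-formylation of F9 (MgCl2, Et3N, paraformaldehyde, MeCN, reflux) can only enter the one open position next to the hydroxyl and gives salicylaldehyde 9, where the route is rejoined.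

**Further compounds**
F1 | step 9 | (4S)-4-benzyl-3-[(2R)-2-(benzyloxy)-3-(4,6-bis(benzyloxy)-3-{(2S,4R)-7-(benzyloxy)-2-[3,4-bis(benzyloxy)phenyl]chroman-4-yl}-2-hydroxyphenyl)propanoyl]oxazolidin-2-one | c1ccccc1COc1ccc2c(c1)O[C@H](c1ccc(OCc3ccccc3)c(OCc3ccccc3)c1)C[C@H]2c1c(OCc2ccccc2)cc(OCc2ccccc2)c(C[C@@H](OCc2ccccc2)C(=O)N2C(=O)OC[C@@H]2Cc2ccccc2)c1O
F2 | step 9 | (3R)-3,5,7-tris(benzyloxy)-8-{(2S,4R)-7-(benzyloxy)-2-[3,4-bis(benzyloxy)phenyl]chroman-4-yl}chroman-2-one | c1ccccc1COc1ccc2c(c1)O[C@H](c1ccc(OCc3ccccc3)c(OCc3ccccc3)c1)C[C@H]2c1c(OCc2ccccc2)cc(OCc2ccccc2)c2c1OC(=O)[C@H](OCc1ccccc1)C2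
F3 | step 13 | (3S)-5,7-bis(benzyloxy)-8-{(2S,4R)-7-(benzyloxy)-2-[3,4-bis(benzyloxy)phenyl]chroman-4-yl}-3-(tert-butyldimethylsilyloxy)chroman-2-ol | c1ccccc1COc1ccc2c(c1)O[C@H](c1ccc(OCc3ccccc3)c(OCc3ccccc3)c1)C[C@H]2c1c(OCc2ccccc2)cc(OCc2ccccc2)c2c1OC(O)[C@@H](O[Si](C)(C)C(C)(C)C)C2
F4 | step 13 | (3S)-5,7-bis(benzyloxy)-8-{(2S,4R)-7-(benzyloxy)-2-[3,4-bis(benzyloxy)phenyl]chroman-4-yl}-3-(tert-butyldimethylsilyloxy)chroman-2-yl acetate | c1ccccc1COc1ccc2c(c1)O[C@H](c1ccc(OCc3ccccc3)c(OCc3ccccc3)c1)C[C@H]2c1c(OCc2ccccc2)cc(OCc2ccccc2)c2c1OC(OC(C)=O)[C@@H](O[Si](C)(C)C(C)(C)C)C2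
F5 | step 13 | (2R,3S)-5,7-bis(benzyloxy)-8-{(2S,4R)-7-(benzyloxy)-2-[3,4-bis(benzyloxy)phenyl]chroman-4-yl}-3-(tert-butyldimethylsilyloxy)-2-[3,4,5-tris(benzyloxy)phenyl]chroman | c1ccccc1COc1ccc2c(c1)O[C@H](c1ccc(OCc3ccccc3)c(OCc3ccccc3)c1)C[C@H]2c1c(OCc2ccccc2)cc(OCc2ccccc2)c2c1O[C@H](c1cc(OCc3ccccc3)c(OCc3ccccc3)c(OCc3ccccc3)c1)[C@@H](O[Si](C)(C)C(C)(C)C)C2
F6 | step 13 | (2R,3S)-5,7-bis(benzyloxy)-8-{(2S,4R)-7-(benzyloxy)-2-[3,4-bis(benzyloxy)phenyl]chroman-4-yl}-2-[3,4,5-tris(benzyloxy)phenyl]chroman-3-ol | c1ccccc1COc1ccc2c(c1)O[C@H](c1ccc(OCc3ccccc3)c(OCc3ccccc3)c1)C[C@H]2c1c(OCc2ccccc2)cc(OCc2ccccc2)c2c1O[C@H](c1cc(OCc3ccccc3)c(OCc3ccccc3)c(OCc3ccccc3)c1)[C@@H](O)C2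
F7 | step 13 | (2R)-5,7-bis(benzyloxy)-8-{(2S,4R)-7-(benzyloxy)-2-[3,4-bis(benzyloxy)phenyl]chroman-4-yl}-2-[3,4,5-tris(benzyloxy)phenyl]chroman-3-one | c1ccccc1COc1ccc2c(c1)O[C@H](c1ccc(OCc3ccccc3)c(OCc3ccccc3)c1)C[C@H]2c1c(OCc2ccccc2)cc(OCc2ccccc2)c2c1O[C@H](c1cc(OCc3ccccc3)c(OCc3ccccc3)c(OCc3ccccc3)c1)C(=O)C2
F8 | step 13 | (2R,3R)-5,7-bis(benzyloxy)-8-{(2S,4R)-7-(benzyloxy)-2-[3,4-bis(benzyloxy)phenyl]chroman-4-yl}-2-[3,4,5-tris(benzyloxy)phenyl]chroman-3-ol | c1ccccc1COc1ccc2c(c1)O[C@H](c1ccc(OCc3ccccc3)c(OCc3ccccc3)c1)C[C@H]2c1c(OCc2ccccc2)cc(OCc2ccccc2)c2c1O[C@H](c1cc(OCc3ccccc3)c(OCc3ccccc3)c(OCc3ccccc3)c1)[C@H](O)C2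
F9 | step 5 | 3,5-bis(benzyloxy)-2-{(2S,4R)-7-(benzyloxy)-2-[3,4-bis(benzyloxy)phenyl]chroman-4-yl}phenol | c1ccccc1COc1ccc2c(c1)O[C@H](c1ccc(OCc3ccccc3)c(OCc3ccccc3)c1)C[C@H]2c1c(OCc2ccccc2)cc(OCc2ccccc2)cc1O
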